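**Retrosynthetic overview**
1. The target comes from one global hydrogenation/hydrogenolysis of a benzhydrol that carries OBn, OCbz and the side-chain alkene.
2. Key disconnection: the ring C aryl–CH(OH) bond. It gives a ring-C aryl bromide and a ring-A/B salicylaldehyde, joined by visible-light-driven Ni catalysis.
3. Ring C is built on the vinyl group of (R)-(–)-linalool by Heck vinylation with a C4 bromo-iodo acid, then dienylketene 6π benzannulation. The C–O stereocentre is bought and never touched.
4. The diaryl ether comes from Ullmann coupling of the 4-OH of 2,4-dihydroxy-6-methylbenzaldehyde with O-benzyl 3-bromo-5-methylphenol.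
5. Ring order: A and B are purchased arenes. C is the only ring formed (Step 3).

Assumption: CIP analysis of the given SMILES gives (R) at the carbinol. This maps onto commercial (R)-(–)-linalool, because vinyl and aryl hold the same CIP rank, and the ee of the linalool is carried through unchanged.

**Step 1**
Reactants: 1 but-3-ynoic acid
Product: 2 (E)-3-bromo-4-iodobut-3-enoic acid (I cis to CH2CO2H, trans to Br)
Conditions: IBr (1.05 equiv), CH2Cl2, –78 → –20 °C, dark
Reagents that add atoms: iodine monobromide, BrI
Why: Electrophilic anti-iodobromination of a terminal alkyne via an iodirenium ion puts I on the terminal carbon and Br on the internal carbon from the opposite face, giving the E isomer whose C–I bond is cis to CH2CO2H, the geometry needed for ring closure in Step 3.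

**Step 2**
Reactants: 2 (E)-3-bromo-4-iodobut-3-enoic acid; 3 (R)-(–)-linalool (2 equiv)
Product: 4 (3E,5E,7R)-3-bromo-7-hydroxy-7,11-dimethyldodeca-3,5,10-trienoic acid
Conditions: Pd(OAc)2 (5 mol %), Ag2CO3 (1.2 equiv), MeCN, 45 °C, dark; pH 5 work-up
Reagents that add atoms: none
Why: In this Mizoroki–Heck vinylation, ligand-free Pd inserts into C(sp2)–I only (C–Br is inert at 45 °C) and adds to the CH2 terminus of the vinyl group; because the carbinol carbon bears no H, β-hydride elimination can only give the E,E-diene, the trisubstituted alkene is a spectator, and the bought stereocentre (C7) is not involved and stays (R).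

**Step 3**
Reactants: 4 the trienoic acid
Product: 5 benzyl {5-bromo-2-[(2R)-2-hydroxy-6-methylhept-5-en-2-yl]phenyl} carbonate
Conditions: CbzCl (2.5 equiv), Et3N (4 equiv), THF, 0 → 40 °C
Reagents that add atoms: benzyl chloroformate, O=C(Cl)OCc1ccccc1
Why: In this dienylketene benzannulation, the mixed carbonic anhydride undergoes E1cB loss to the dienylketene (C2 and C5 cis across C3=C4), which closes by 6π electrocyclisation (C1–C6); very fast base-mediated tautomerisation of the dienone outruns retro-aldol, the phenol is trapped as its hydrogenolysable Cbz carbonate, and the hindered tertiary OH and its stereocentre are untouched under these basic conditions.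

**Step 4**
Reactants: 6 3-bromo-5-methylphenol
Product: 7 1-(benzyloxy)-3-bromo-5-methylbenzene
Conditions: BnBr, K2CO3, acetone, reflux
Reagents that add atoms: benzyl bromide, BrCc1ccccc1
Why: This Williamson etherification masks the ring-A phenol so that it cannot self-couple in Step 5, and the group is removed at no step cost in Step 7.

**Step 5**
Reactants: 7 1-(benzyloxy)-3-bromo-5-methylbenzene; 8 2,4-dihydroxy-6-methylbenzaldehyde
Product: 9 4-[3-(benzyloxy)-5-methylphenoxy]-2-hydroxy-6-methylbenzaldehyde
Conditions: CuI (10 mol %), picolinic acid (20 mol %), K3PO4, DMSO, 100 °C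
Reagents that add atoms: none
Why: In this Ullmann-type Cu-catalysed O-arylation, only the more acidic, unhindered 4-OH reacts, because the 2-OH is locked in a hydrogen bond to the flanking CHO; buying the aldehyde fixes the ring-B substitution pattern (CH2 site ortho to OH and CH3, para to OAr) without any regiochemical step.

**Step 6**
Reactants: 5 the ring-C aryl bromide; 9 the ring-A/B salicylaldehyde (1.2 equiv)
Product: 10 benzyl {5-[{4-[3-(benzyloxy)-5-methylphenoxy]-2-hydroxy-6-methylphenyl}(hydroxy)methyl]-2-[(2R)-2-hydroxy-6-methylhept-5-en-2-yl]phenyl} carbonate (about 1:1 epimers at the benzhydrol carbon)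
Conditions: NiBr2(dppe) (10 mol %), [Ir(ppy)2(dtbbpy)]PF6 (1 mol %), Hantzsch ester (2 equiv), K3PO4 (1 equiv), THF–MeCN, 450 nm LEDs, 35 °C
Reagents that add atoms: none (the Hantzsch ester delivers only H)
Why: Proposed new method: a metal-powder-free, light-driven Ni-catalysed Grignard-type 1,2-addition of an aryl bromide to an unprotected, di-ortho-substituted salicylaldehyde, in which excited Ir(III) is reductively quenched by the Hantzsch ester, Ir(II) (about –1.5 V) reduces Ni(II) to Ni(0), and Ni(0) inserts into the unhindered C–Br bond of 5; Br/phenoxide exchange then binds 9 as a κ2-O,O chelate that holds the hindered, electron-rich C=O cis to the Ni–aryl bond so that migratory insertion becomes intramolecular, and protonolysis by the pyridinium by-product releases 10 and Ni(II) for re-reduction; 450 nm light is absorbed only by the dye, so the UV-labile o-hydroxybenzyl alcohol motifs are not excited; the closest known reaction types are Ni–phosphine/Zn reductive arylation of aromatic aldehydes and photochemically driven Co-catalysed addition of aryl iodides to aldehydes; the new carbinol centre is uncontrolled and is erased in Step 7, while the (R) centre is untouched.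

**Step 7**
Reactants: 10 the benzhydrol
Product: 11 target, 2-[(2R)-2-hydroxy-6-methylheptan-2-yl]-5-{[2-hydroxy-4-(3-hydroxy-5-methylphenoxy)-6-methylphenyl]methyl}phenol
Conditions: H2 (3 bar), 10 % Pd/C, EtOAc–EtOH, rt, neutral
Reagents that add atoms: none
Why: One catalytic hydrogenation/hydrogenolysis saturates the trisubstituted alkene, cleaves the OBn and OCbz groups (toluene, CO2) and hydrogenolyses the secondary, doubly benzylic, o-hydroxy-activated C–OH to CH2, while the sterically shielded tertiary mono-benzylic C–OH and the diaryl ether survive in neutral medium, so (R) is retained.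

**Compound list**
1 | but-3-ynoic acid | C#CCC(=O)O | starting material
2 | (E)-3-bromo-4-iodobut-3-enoic acid | OC(=O)C/C(Br)=C\I | intermediate
3 | (R)-(–)-linalool | C=C[C@](C)(O)CCC=C(C)C | starting material
4 | (3E,5E,7R)-3-bromo-7-hydroxy-7,11-dimethyldodeca-3,5,10-trienoic acid | OC(=O)C/C(Br)=C\C=C\[C@](C)(O)CCC=C(C)C | intermediate
5 | benzyl {5-bromo-2-[(2R)-2-hydroxy-6-methylhept-5-en-2-yl]phenyl} carbonate | O=C(OCc1ccccc1)Oc1cc(Br)ccc1[C@](C)(O)CCC=C(C)C | intermediate
6 | 3-bromo-5-methylphenol | Cc1cc(O)cc(Br)c1 | starting material
7 | 1-(benzyloxy)-3-bromo-5-methylbenzene | Cc1cc(Br)cc(OCc2ccccc2)c1 | intermediate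
8 | 2,4-dihydroxy-6-methylbenzaldehyde | Cc1cc(O)cc(O)c1C=O | starting material
9 | 4-[3-(benzyloxy)-5-methylphenoxy]-2-hydroxy-6-methylbenzaldehyde | Cc1cc(OCc2ccccc2)cc(Oc2cc(C)c(C=O)c(O)c2)c1 | intermediate
10 | benzhydrol coupling product (epimers at CHOH, 7R) | Cc1cc(OCc2ccccc2)cc(Oc2cc(C)c(C(O)c3ccc([C@](C)(O)CCC=C(C)C)c(OC(=O)OCc4ccccc4)c3)c(O)c2)c1 | intermediate
11 | 2-[(2R)-2-hydroxy-6-methylheptan-2-yl]-5-{[2-hydroxy-4-(3-hydroxy-5-methylphenoxy)-6-methylphenyl]methyl}phenol | Cc1cc(O)cc(Oc2cc(C)c(Cc3ccc([C@](C)(O)CCCC(C)C)c(O)c3)c(O)c2)c1 | target

**Step count**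
Total steps: 7. Longest linear sequence: 5 (Steps 1 → 2 → 3 → 6 → 7).

**Three steps most likely to fail**
1. **Step 6 (proposed new step).**
   - Risks: protodebromination of 5, and slow insertion into the hindered, electron-rich aldehyde. Any diarylmethane formed by in situ o-quinone-methide reduction is harmless, because it converges on 11 in Step 7.
   - Fallback (known chemistry, +1 step): Pd-catalysed Miyaura borylation of 5 to the boronic acid, then a thermal Petasis borono-Mannich reaction with 9 and dibenzylamine. The benzhydryl C–N bond is cleaved in the same Step 7 hydrogenolysis.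
2. **Step 2 (Heck on the free bromo-iodo acid).**
   - Risks: carboxylate-induced O-vinylation or π-allyl lactonisation, and a second insertion at C–Br.
   - Fallback: buy ring C instead of building it. (R)-Propylene oxide with isopentylMgBr/CuI gives (R)-6-methylheptan-2-ol, which is converted to its 2,4,6-triisopropylbenzoate. Treatment with s-BuLi/TMEDA, then a 2-(benzyloxy)-4-bromophenylboronic ester, stereospecific 1,2-metallate shift and H2O2 replaces H by aryl with retention. This gives the saturated O-benzyl analogue of 5, which enters at Step 6.
3. **Step 3 (ketene generation from the mixed carbonate).**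
   - Risk: collapse to the benzyl ester instead of E1cB.
   - Fallback: change the pericyclic precursor. Run Steps 1–2 on methyl but-3-ynoate and convert the dienoate into the trienyl silyl ketene acetal (LiHMDS, TBSCl). Close ring C by thermal 6π electrocyclisation with loss of MeOH to the aryl silyl ether, and remove the silyl group with fluoride before Step 7.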